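**Plan**

- Retrosynthesis: cut first the side-chain bond between the ketone carbon C2' and the heptadecenyl chain, which leaves an acetic acid arm on the ring and oleic acid (used with loss of CO2). Then cut the ring bond between the enone carbonyl carbon C1 and the vinyl α-carbon C2.
- Enabling feature: the carbinol carbon C5 of the cyclohexenone carries two CH2–C(=O) arms (ring C6–C1 and side-chain C1'–C2'), a hidden 3-hydroxyglutarate. Tying both carbonyls into a six-membered cyclic anhydride (an oxane-2,6-dione, a temporary ring) gives an achiral, mirror-symmetric precursor whose third arm on C5 is a (Z)-3-iodoallyl group (the future C4–C3=C2).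
- Forward: Barbier propargylation of dimethyl 3-oxopentanedioate, alkyne to (Z)-vinyl iodide, saponification, anhydride closure. The cyclohexenone, the only ring of the target, then arises in step 6 by a nickel-catalysed electroreductive alkenyl–acyl coupling that opens the anhydride ring and leaves the acid arm.
- Stereochemistry: C5 is set in step 6 by catalyst-controlled choice between the two enantiotopic anhydride carbonyls. The ring cis-alkene comes from the Z-vinyl iodide and the chain Z-alkene from oleic acid.
- The chain is joined last by nickel-catalysed decarboxylative coupling of the oleic acid N-hydroxyphthalimide ester with the 2-pyridyl thioester of the acid arm.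

Key step: step 6

Remark on the chemistry: the sense of induction of the chiral nickel catalyst in step 6 cannot be predicted with confidence; the ligand antipode that delivers (S)-9 is to be chosen by experiment, both antipodes being available. The 5-hydroxycyclohex-2-enone unit can dehydrate towards a phenol, so every step after step 6 is run near neutrality.

**Step 1**
Reactants: 1 dimethyl 3-oxopentanedioate; 2 3-bromoprop-1-yne (propargyl bromide)
Product: 4 dimethyl 3-hydroxy-3-(prop-2-yn-1-yl)pentanedioate, via allenylzinc bromide 3 (not isolated)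
Conditions: Zn dust, THF/sat. aq. NH4Cl, 0 °C to rt
Reagents that add atoms: none
Why: Barbier-type propargylation, in which the allenylzinc species formed on the metal adds through an SE2' six-membered transition state to the ketone carbonyl to give the homopropargylic tertiary alcohol, the aqueous NH4Cl medium holding back enolisation of the β-keto diester; the product is achiral because C3 carries two identical arms.

**Step 2**
Reactants: 4 dimethyl 3-hydroxy-3-(prop-2-yn-1-yl)pentanedioate
Product: 5 dimethyl 3-hydroxy-3-(3-iodoprop-2-yn-1-yl)pentanedioate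
Conditions: N-iodosuccinimide, AgNO3 (10 mol %), acetone, rt, dark
Reagents that add atoms: N-iodosuccinimide, O=C1CCC(=O)N1I
Why: Silver-catalysed electrophilic iodination of the terminal alkyne (through the silver acetylide) is selective for the acetylenic C–H and should leave the tertiary alcohol and the esters untouched.

**Step 3**
Reactants: 5 dimethyl 3-hydroxy-3-(3-iodoprop-2-yn-1-yl)pentanedioate
Product: 6 dimethyl 3-hydroxy-3-[(2Z)-3-iodoprop-2-en-1-yl]pentanedioate
Conditions: 2-nitrobenzenesulfonohydrazide, Et3N, THF/i-PrOH, rt
Reagents that add atoms: none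
Why: Diimide reduction, in which diimide released from the sulfonohydrazide transfers two hydrogens suprafacially to the iodoalkyne and should give the (Z)-iodoalkene without touching the esters or the C–I bond.

**Step 4**
Reactants: 6 dimethyl 3-hydroxy-3-[(2Z)-3-iodoprop-2-en-1-yl]pentanedioate
Product: 7 3-hydroxy-3-[(2Z)-3-iodoprop-2-en-1-yl]pentanedioic acid
Conditions: LiOH, THF/H2O, 0 °C to rt; then 1 M HCl to pH 2
Reagents that add atoms: lithium hydroxide, [Li+].[OH-]
Why: Saponification of both methyl esters by acyl–oxygen cleavage, to which the vinyl iodide and the tertiary alcohol should be inert in the cold.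

**Step 5**
Reactants: 7 3-hydroxy-3-[(2Z)-3-iodoprop-2-en-1-yl]pentanedioic acid
Product: 8 4-hydroxy-4-[(2Z)-3-iodoprop-2-en-1-yl]oxane-2,6-dione
Conditions: N,N'-dicyclohexylcarbodiimide, THF, 0 °C to rt; filter, use dry
Reagents that add atoms: none
Why: Carbodiimide-mediated cyclodehydration of the 1,5-diacid to the six-membered cyclic anhydride, as is usual for 3-hydroxy-3-alkylglutaric acids, whose hindered tertiary hydroxyl is not acylated.

**Step 6**
Reactants: 8 4-hydroxy-4-[(2Z)-3-iodoprop-2-en-1-yl]oxane-2,6-dione
Product: 9 2-[(1S)-1-hydroxy-5-oxocyclohex-3-en-1-yl]acetic acid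
Conditions: NiBr2(MeOCH2CH2OMe) (10 mol %), C2-symmetric 4,4'-dibenzyl-4,4',5,5'-tetrahydro-2,2'-bioxazole (12 mol %; ligand enantiomer chosen for (S)-9), undivided cell, Zn anode, nickel-foam cathode, LiBr, DMA, 0.02 M, 0 °C, constant current, about 2.2 F/mol; then aq. citric acid
Reagents that add atoms: none
Why: Proposed new method: cathodically generated zerovalent nickel bearing the chiral bi(oxazoline) should insert into the C(sp2)–I bond of 8 with retention of the Z geometry, and the alkenylnickel (after one-electron reduction) should cleave one acyl C–O bond of the tethered anhydride and reductively eliminate the enone C(=O)–CH= bond, the carboxylate leaving group staying in the molecule as the acetic acid arm. The closest known reaction types are the nickel-catalysed reductive acylation of organic halides with carboxylic anhydrides, the nickel-catalysed enantioselective desymmetrisation of cyclic meso-anhydrides with carbon nucleophiles or radicals, and nickel-catalysed electroreductive couplings of alkenyl halides; their intramolecular, enantiotopic-group-selective combination is the new element. The cyclohexenone ring closes in a 6-exo-trig mode at the anhydride carbonyl through a bicyclo[3.3.1]-like transition state in which the iodoallyl arm is axial on the oxanedione ring. The carbinol carbon is already present as a prochiral centre and becomes the (S)-stereocentre when the chiral nickel complex selects one of the two enantiotopic carbonyl groups, so control is by the ligand alone. The step needs C–I insertion to outrun reduction of the anhydride or the product enone, which holding the electrode at the potential of the nickel couple should secure, and cyclisation to outrun protodeiodination and dimerisation, which the fixed Z geometry, the six-atom reach and high dilution should secure. Because the leaving group is an internal carboxylate, no alkoxide base is released and the β-hydroxy enone should survive.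

**Step 7**
Reactants: 9 2-[(1S)-1-hydroxy-5-oxocyclohex-3-en-1-yl]acetic acid
Product: 10 S-pyridin-2-yl 2-[(1S)-1-hydroxy-5-oxocyclohex-3-en-1-yl]ethanethioate
Conditions: 2,2'-dipyridyl disulfide, PPh3 (premixed), CH2Cl2, 0 °C
Reagents that add atoms: 2,2'-dipyridyl disulfide, c1ccc(SSc2ccccn2)nc1
Why: Mukaiyama redox condensation (Corey–Nicolaou-type thioesterification) activates the acid under neutral conditions, under which the hindered tertiary hydroxyl and the enone should not react and the stereocentre is untouched.

**Step 8**
Reactants: 11 oleic acid, (9Z)-octadec-9-enoic acid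
Product: 12 1,3-dioxoisoindolin-2-yl (9Z)-octadec-9-enoate
Conditions: N-hydroxyphthalimide, N,N'-diisopropylcarbodiimide, DMAP (cat.), CH2Cl2, rt
Reagents that add atoms: N-hydroxyphthalimide, O=C1c2ccccc2C(=O)N1O
Why: Steglich-type carbodiimide esterification should give the redox-active N-acyloxyphthalimide without disturbing the Z-alkene.

**Step 9**
Reactants: 10 S-pyridin-2-yl 2-[(1S)-1-hydroxy-5-oxocyclohex-3-en-1-yl]ethanethioate; 12 1,3-dioxoisoindolin-2-yl (9Z)-octadec-9-enoate
Product: 13 (5R)-5-hydroxy-5-[(10Z)-2-oxononadec-10-en-1-yl]cyclohex-2-en-1-one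
Conditions: NiBr2(MeOCH2CH2OMe) (10 mol %), 4,4'-di-tert-butyl-2,2'-bipyridine (11 mol %), Zn dust, THF/DMA, rt; then aq. NH4Cl
Reagents that add atoms: none
Why: Nickel-catalysed decarboxylative cross-electrophile ketone synthesis, in which reduced nickel fragments the redox-active ester to CO2 and the primary (Z)-heptadec-8-enyl radical, this radical is captured by the acylnickel formed by insertion into the C(acyl)–S bond of 10, and reductive elimination should give the ketone without touching the stereocentre or either alkene.

**Compound list**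

1 | dimethyl 3-oxopentanedioate | COC(=O)CC(=O)CC(=O)OC | starting material
2 | 3-bromoprop-1-yne (propargyl bromide) | C#CCBr | starting material
3 | allenylzinc bromide, bromo(propa-1,2-dien-1-yl)zinc (not isolated) | C=C=C[Zn]Br | intermediate
4 | dimethyl 3-hydroxy-3-(prop-2-yn-1-yl)pentanedioate | COC(=O)CC(O)(CC#C)CC(=O)OC | intermediate
5 | dimethyl 3-hydroxy-3-(3-iodoprop-2-yn-1-yl)pentanedioate | COC(=O)CC(O)(CC#CI)CC(=O)OC | intermediate
6 | dimethyl 3-hydroxy-3-[(2Z)-3-iodoprop-2-en-1-yl]pentanedioate | COC(=O)CC(O)(C/C=C\I)CC(=O)OC | intermediate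
7 | 3-hydroxy-3-[(2Z)-3-iodoprop-2-en-1-yl]pentanedioic acid | OC(=O)CC(O)(C/C=C\I)CC(=O)O | intermediate
8 | 4-hydroxy-4-[(2Z)-3-iodoprop-2-en-1-yl]oxane-2,6-dione | O=C1CC(O)(C/C=C\I)CC(=O)O1 | intermediate
9 | 2-[(1S)-1-hydroxy-5-oxocyclohex-3-en-1-yl]acetic acid | OC(=O)C[C@]1(O)CC=CC(=O)C1 | intermediate
10 | S-pyridin-2-yl 2-[(1S)-1-hydroxy-5-oxocyclohex-3-en-1-yl]ethanethioate | O=C(C[C@]1(O)CC=CC(=O)C1)Sc1ccccn1 | intermediate
11 | oleic acid, (9Z)-octadec-9-enoic acid | CCCCCCCC/C=C\CCCCCCCC(=O)O | starting material
12 | 1,3-dioxoisoindolin-2-yl (9Z)-octadec-9-enoate | CCCCCCCC/C=C\CCCCCCCC(=O)ON1C(=O)c2ccccc2C1=O | intermediate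
13 | (5R)-5-hydroxy-5-[(10Z)-2-oxononadec-10-en-1-yl]cyclohex-2-en-1-one | CCCCCCCC/C=C\CCCCCCCC(=O)C[C@]1(O)CC=CC(=O)C1 | target

**Step count**

Total steps: 9. Longest linear sequence: 8 (steps 1 to 7, then step 9; step 8 is the side branch).

**Steps most likely to fail**

1. Step 6. The chiral nickel complex may discriminate poorly between the two enantiotopic carbonyls, or the alkenylnickel may be protonated or dimerise before it acylates. The fallback uses known chemistry, sets out from anhydride 8 and comes back at acid 9.
   - Organocatalytic desymmetrising alcoholysis of 8 with allyl alcohol and a cinchona-alkaloid-derived thiourea (MTBE, −20 °C; pseudo-enantiomer chosen for the S series) should give (3S)-3-hydroxy-3-[(2Z)-3-iodoprop-2-en-1-yl]-5-oxo-5-(prop-2-en-1-yloxy)pentanoic acid F1.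
   - The free acid is reduced through its isobutyl mixed anhydride (i-BuOCOCl, N-methylmorpholine, then NaBH4, THF/H2O, −15 °C) to prop-2-en-1-yl (3S)-3,5-dihydroxy-3-[(2Z)-3-iodoprop-2-en-1-yl]pentanoate F2.
   - F2 is oxidised without delay with Dess–Martin periodinane to prop-2-en-1-yl (3S)-3-hydroxy-3-[(2Z)-3-iodoprop-2-en-1-yl]-5-oxopentanoate F3.
   - An intramolecular Nozaki–Hiyama–Kishi reaction (CrCl2, NiCl2 cat., DMSO, rt) then closes the same carbonyl-carbon to vinyl-carbon bond and should give prop-2-en-1-yl 2-[(1S)-1,5-dihydroxycyclohex-3-en-1-yl]acetate F4 as both C5 epimers.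
   - MnO2 (CH2Cl2) converges both epimers on prop-2-en-1-yl 2-[(1S)-1-hydroxy-5-oxocyclohex-3-en-1-yl]acetate F5.
   - Deallylation with Pd(PPh3)4 (cat.) and morpholine in THF returns acid 9.

2. Step 9. The heptadecenyl radical may add to the enone (conjugate addition) or be reduced before the acylnickel captures it. The fallback replaces the radical by a two-electron acyl Negishi (Fukuyama-type) coupling; it sets out from 12 (with thioester 10) and comes back at 13.
   - Visible-light iododecarboxylation of 12 (LiI, PPh3 cat., blue LED, acetone) should give (8Z)-1-iodoheptadec-8-ene F6.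
   - Zinc insertion (Zn dust, LiCl, THF) gives [(8Z)-heptadec-8-en-1-yl]zinc iodide F7.
   - F7 (about 3 equiv, to allow for the free hydroxyl) is coupled with 10 using PdCl2(PPh3)2 (5 mol %) in THF/toluene at rt to give 13.

3. Step 7. Carboxyl activation next to the free tertiary hydroxyl may lead to β-lactonisation or to dehydration towards the phenol. The fallback masks the hydroxyl for the last stages; it sets out from 9 and comes back at 13.
   - N,O-bis(trimethylsilyl)acetamide (CH2Cl2, rt) gives trimethylsilyl 2-[(1S)-5-oxo-1-(trimethylsilyloxy)cyclohex-3-en-1-yl]acetate F8, which is not isolated.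
   - Brief methanolysis of the silyl ester gives 2-[(1S)-5-oxo-1-(trimethylsilyloxy)cyclohex-3-en-1-yl]acetic acid F9.
   - Thioesterification as in step 7 gives S-pyridin-2-yl 2-[(1S)-5-oxo-1-(trimethylsilyloxy)cyclohex-3-en-1-yl]ethanethioate F10.
   - Coupling with 12 as in step 9 gives (5R)-5-[(10Z)-2-oxononadec-10-en-1-yl]-5-(trimethylsilyloxy)cyclohex-2-en-1-one F11.
   - Aqueous citric acid in THF at 0 °C removes the silyl ether to give 13.

**Further compounds**

F1 | step 6 | (3S)-3-hydroxy-3-[(2Z)-3-iodoprop-2-en-1-yl]-5-oxo-5-(prop-2-en-1-yloxy)pentanoic acid | C=CCOC(=O)C[C@](O)(C/C=C\I)CC(=O)O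
F2 | step 6 | prop-2-en-1-yl (3S)-3,5-dihydroxy-3-[(2Z)-3-iodoprop-2-en-1-yl]pentanoate | C=CCOC(=O)C[C@](O)(C/C=C\I)CCO
F3 | step 6 | prop-2-en-1-yl (3S)-3-hydroxy-3-[(2Z)-3-iodoprop-2-en-1-yl]-5-oxopentanoate | C=CCOC(=O)C[C@](O)(C/C=C\I)CC=O
F4 | step 6 | prop-2-en-1-yl 2-[(1S)-1,5-dihydroxycyclohex-3-en-1-yl]acetate (both C5 epimers) | C=CCOC(=O)C[C@]1(O)CC=CC(O)C1
F5 | step 6 | prop-2-en-1-yl 2-[(1S)-1-hydroxy-5-oxocyclohex-3-en-1-yl]acetate | C=CCOC(=O)C[C@]1(O)CC=CC(=O)C1
F6 | step 9 | (8Z)-1-iodoheptadec-8-ene | CCCCCCCC/C=C\CCCCCCCI
F7 | step 9 | [(8Z)-heptadec-8-en-1-yl]zinc iodide | CCCCCCCC/C=C\CCCCCCC[Zn]I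
F8 | step 7 | trimethylsilyl 2-[(1S)-5-oxo-1-(trimethylsilyloxy)cyclohex-3-en-1-yl]acetate | C[Si](C)(C)OC(=O)C[C@]1(O[Si](C)(C)C)CC=CC(=O)C1
F9 | step 7 | 2-[(1S)-5-oxo-1-(trimethylsilyloxy)cyclohex-3-en-1-yl]acetic acid | OC(=O)C[C@]1(O[Si](C)(C)C)CC=CC(=O)C1
F10 | step 7 | S-pyridin-2-yl 2-[(1S)-5-oxo-1-(trimethylsilyloxy)cyclohex-3-en-1-yl]ethanethioate | O=C(C[C@]1(O[Si](C)(C)C)CC=CC(=O)C1)Sc1ccccn1
F11 | step 7 | (5R)-5-[(10Z)-2-oxononadec-10-en-1-yl]-5-(trimethylsilyloxy)cyclohex-2-en-1-one | CCCCCCCC/C=C\CCCCCCCC(=O)C[C@]1(O[Si](C)(C)C)CC=CC(=O)C1
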